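Time came first. In the blue run, the very flask asked about, L stood at 17.3% after 5.00 h and 17.1% after 6.00 h, one level within the scatter, while X kept falling.

common to all: X 0.30 M; E 0.285 M

|  | temperature | remark | time |
|---|---|---|---|
| blue | −20 °C | the very flask that is asked about, followed so far |  |
| teal | −35 °C | run made earlier |  |
| flask | −20 °C |  | 8.0 h |

- blue (time / h: L / %, X / %): 1.50: 11.5, 42.5; 3.00: 15.5, 32.0; 5.00: 17.3, 27.4; 6.00: 17.1, 25.7
- teal (time / h: L / %, X / %): 3.00: 4.5, 72.2; 6.00: 9.8, 57.4; 10.0: 15.8, 48.8; 12.0: 18.2, 45.7

(each reading ± 0.5 percentage points)

- spring: at 8.0 h add E, 50.0% of the amount charged, then wait 2.5 h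
- winter: at 8.0 h add X, 50.0% of the amount charged, then wait 2.5 h
- dusk: change nothing and wait 2.5 h more
- noon: at 8.0 h raise the temperature by 25 K, then wait 2.5 h

- the volume of additions can be left aside
- the numbers in the tables scatter with a standard deviation of 0.5 percentage points
- a reading or a percentage of L counts all its forms, free or not

- L, in percent of the X first charged, at 8.0 h
- the option that brings most further L ("none" if no option brings more than 2 percentage points) (spring / winter / dusk / noon / none)
- L present, in percent of the X first charged, after spring
- L present, in percent of the X first charged, after winter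

I took that level as the plateau P = 17.2% of blue, and let the gap g = P − L shrink as dg/dt = −λg, which integrates to g(t) = g(a)·exp(−λ(t − a)) from any earlier time a. The gaps at 1.50 h and 3.00 h gave 0.807 /h, the gap-closing constant λ: the rate at which L closes on its plateau, per unit of gap. It is a rough reading, since the second gap carries a scatter of 0.5 percentage points. At 8.0 h the gap was then 0.03 points, and the further 2.5 h could bring 0.026 points, well under the 2 points that counts. So I committed to P for L at 8.0 h and to no gain from waiting; λ put no price on additions.

The forecast gave 18%, chose spring, and put L at 32% after spring and 18.3% after winter: “The stall looks like E running out, not equilibrium.”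

The flask gave 17.1%. The best option was spring, with 33.9% after spring and 17.1% after winter.

    X + E → G (k = 2.80 /M/h, Ea = 64.0 kJ/mol)
    E + G → D (k = 7.00 /M/h, Ea = 54.0 kJ/mol)
    E + D → L (k = 8.70 /M/h, Ea = 41.0 kJ/mol)
    2 X → Z (k = 0.100 /M/h, Ea = 62.0 kJ/mol)
    X ⇌ J (K = 1.00, k = 0.140 /h, Ea = 86.0 kJ/mol, ΔH = 24.0 kJ/mol)
    Q ⇌ L, rate k6*(cs6 - [L]) while solid is left; crystals form when [L] > cs6 (solubility = 3.10 mM, k = 50.0 /h)
    (constants at −20 °C)

Blue stalled because its E, the limiting reagent, was used up, with 0.0399% of its charge free at 8.00 h; the same run without that using up gave 88.5% of L against 17.1%. Waiting brought 0.013 points where λ had put 0.026 points, and spring gained 17 points.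

The earlier runs and the new flask are simulated on assumed constants, and the scatter is random.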